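**Retrosynthetic overview** (suffix u = upper flavan unit with rings A, B, C; suffix l = lower unit with benzo ring D, catechol ring E, pyran ring F)
1. The target comes from global hydrogenolysis of its deca-benzyl ether. The 2,3-cis-3,4-trans diol of ring F comes from hydroboration–oxidation of a 3-benzyloxyflav-3-ene, anti to the C2l aryl.
2. Ring F (formed second) comes from Juliá–Colonna epoxidation of a ring-D chalcone and acid cyclisation, which sets C2l. The chalcone comes from the ring-D aryl bromide by Stille acetylation and Claisen–Schmidt condensation.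
3. The strategy rests on ring C of the upper flavan (O1u, C2u, C3u, C4u, C4au, C8au), which carries the ring-B aryl on C2u, oxygen on C3u and the ring-D aryl on C4u all cis. The C3u hydroxyl comes from a C3u–Si bond (Tamao oxidation, retention). Ring C (formed first) comes from a [4+2] addition of a ring-A ortho-quinone methide to a (Z)-styrylsilane, which forms C3u–C4u and O1u–C2u.
4. The ortho-hydroxybenzhydrol comes from monolithiated 4,6-dibromopyrogallol tribenzyl ether and 3,4-bis(benzyloxy)salicylaldehyde. The (Z)-styrylsilane comes from 3,4-bis(benzyloxy)benzaldehyde by Corey–Fuchs reaction, C-silylation and semihydrogenation.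

Key step: step 9

Remarks on the chemistry: Bn = benzyl. The sense of induction of the phosphoric acid on this untested alkene is checked in the first run; whichever antipode of the acid delivers the drawn enantiomer is used. The CIP label at C4u is S in the benzylated intermediates and R in the target only because the ring-D priority changes; the spatial arrangement is the same throughout.

**Route**

Step 1
Reactants: 1 pyrogallol
Product: 2 1,2,3-tris(benzyloxy)benzene
Conditions: BnBr (3.3 equiv), K2CO3, DMF, N2, 60 °C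
Reagents that add atoms: benzyl bromide, BrCc1ccccc1
Why: Williamson etherification of the three phenols, run under nitrogen so that pyrogallol is not autoxidised in base.

Step 2
Reactants: 2 1,2,3-tris(benzyloxy)benzene
Product: 3 1,2,3-tris(benzyloxy)-4,6-dibromobenzene
Conditions: NBS (2.1 equiv), MeCN, 0 °C to rt, dark
Reagents that add atoms: N-bromosuccinimide, O=C1CCC(=O)N1Br
Why: Electrophilic aromatic bromination goes to C4 and C6, each ortho and para to a benzyloxy group, whereas C5 is para only to the twisted central ether, so the symmetric dibromide should result.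

Step 3
Reactants: 4 2,3,4-trihydroxybenzaldehyde
Product: 5 2,3,4-tris(benzyloxy)benzaldehyde
Conditions: BnBr (3.3 equiv), K2CO3, DMF, 60 °C
Reagents that add atoms: benzyl bromide, BrCc1ccccc1
Why: Williamson etherification of all three phenols.

Step 4
Reactants: 5 2,3,4-tris(benzyloxy)benzaldehyde
Product: 6 3,4-bis(benzyloxy)-2-hydroxybenzaldehyde
Conditions: MgBr2·OEt2 (2 equiv), toluene–Et2O, rt to 60 °C; aq. HCl work-up
Reagents that add atoms: none
Why: Chelation-controlled ether cleavage, in which magnesium held between the formyl oxygen and the ortho ether oxygen activates only that benzyl group toward bromide.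

Step 5
Reactants: 3 1,2,3-tris(benzyloxy)-4,6-dibromobenzene; 6 3,4-bis(benzyloxy)-2-hydroxybenzaldehyde
Product: 9 racemic [3,4-bis(benzyloxy)-2-hydroxyphenyl][2,3,4-tris(benzyloxy)-5-bromophenyl]methanol, via monolithio arene 7 (not isolated), via sodium phenoxide 8 (not isolated)
Conditions: 3, n-BuLi (1.0 equiv), THF, −78 °C; separately 6, NaH (1.05 equiv), THF, 0 °C; phenoxide solution added at −78 °C, then 0 °C; H2O quench
Reagents that add atoms: none
Why: Bromine–lithium exchange on the symmetric dibromide can give only one monolithio arene, which adds 1,2 to the aldehyde of the pre-formed phenoxide; the carbinol centre is racemic and is erased in step 9.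

Step 6
Reactants: 10 3,4-bis(benzyloxy)benzaldehyde
Product: 11 1,2-bis(benzyloxy)-4-(2,2-dibromovinyl)benzene
Conditions: CBr4 (2 equiv), PPh3 (4 equiv), CH2Cl2, 0 °C
Reagents that add atoms: carbon tetrabromide, BrC(Br)(Br)Br
Why: First stage of the Corey–Fuchs reaction, a Wittig-type dibromomethylenation of the aldehyde.

Step 7
Reactants: 11 1,2-bis(benzyloxy)-4-(2,2-dibromovinyl)benzene
Product: 13 benzyl{[3,4-bis(benzyloxy)phenyl]ethynyl}dimethylsilane, via lithium acetylide 12 (not isolated)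
Conditions: n-BuLi (2.1 equiv), THF, −78 to 0 °C; then BnMe2SiCl, −78 °C to rt
Reagents that add atoms: benzylchlorodimethylsilane, C[Si](C)(Cl)Cc1ccccc1
Why: Second stage of the Corey–Fuchs reaction gives the lithium acetylide, which is silylated on carbon by the chlorosilane.

Step 8
Reactants: 13 benzyl{[3,4-bis(benzyloxy)phenyl]ethynyl}dimethylsilane
Product: 14 (Z)-benzyl{2-[3,4-bis(benzyloxy)phenyl]vinyl}dimethylsilane
Conditions: H2 (1 atm), Pd/CaCO3 poisoned with Pb(OAc)2, quinoline, EtOAc–hexane, rt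
Reagents that add atoms: none
Why: Lindlar-type semihydrogenation delivers both hydrogens syn on the poisoned surface, should stop at the (Z)-alkene and should leave aryl benzyl ethers and the benzylsilane untouched.

Step 9
Reactants: 9 racemic ring-A/ring-D ortho-hydroxybenzhydrol; 14 (Z)-benzyl{2-[3,4-bis(benzyloxy)phenyl]vinyl}dimethylsilane (1.5 equiv)
Product: 16 all-cis (2R,3R,4S)-3-(benzyldimethylsilyl)-7,8-bis(benzyloxy)-2-[3,4-bis(benzyloxy)phenyl]-4-[2,3,4-tris(benzyloxy)-5-bromophenyl]chroman, via ortho-quinone methide 15 (not isolated)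
Conditions: TRIP [3,3'-bis(2,4,6-triisopropylphenyl)-1,1'-binaphthyl-2,2'-diyl hydrogen phosphate] (10 mol %; the enantiomer that gives 16), 5 Å molecular sieves, PhCF3, 0 °C to rt
Reagents that add atoms: none
Why: Proposed new method: the phosphoric acid protonates the carbinol of 9, water leaves and the (E)-ortho-quinone methide 15 stays hydrogen-bonded and ion-paired to the chiral phosphate; the silicon-bearing carbon of 14 then bonds to the methide carbon (future C4u) while positive charge builds on the benzylic carbon, which is β to silicon and para to a benzyloxy group, and the quinone oxygen closes on it in an asynchronous concerted inverse-demand hetero-[4+2] addition. The closest known reaction type is the chiral phosphoric acid-catalysed [4+2] cycloaddition of in situ ortho-quinone methides with styrenes to cis-2,4-diarylchromans; a (Z)-vinylsilane has not been used as the 2π partner. Ring C (O1u, C2u, C3u, C4u, C4au, C8au) is closed by the cycloaddition itself, C3u–C4u forming ahead of O1u–C2u in a six-membered transition state. C2u and C3u should come out cis because both new bonds form on one face of the (Z)-alkene (any β-silyl cation is captured from the face that already carries C4u, anti to silicon), C4u is set cis to them by endo approach of the aryl-bearing alkene to the (E)-methide, and the absolute sense is set by the phosphate, which blocks one face of the bound methide. The step needs oxygen to bond to the benzylic and not the silylated carbon, which β-silicon and para-benzyloxy stabilisation secure, and it needs ring closure to outrun protodesilylation or loss of silicon from the β-silyl cation, which the intramolecular oxygen nucleophile, the sieves and the low temperature favour.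

Step 10
Reactants: 16 all-cis 3-silylchroman
Product: 18 all-cis (2R,3R,4S)-7,8-bis(benzyloxy)-2-[3,4-bis(benzyloxy)phenyl]-4-[2,3,4-tris(benzyloxy)-5-bromophenyl]chroman-3-ol, via silanol 17 (not isolated)
Conditions: Bu4NF (3 equiv), THF, 0 °C to rt; then KHCO3, 30% H2O2, MeOH–THF, 40 °C
Reagents that add atoms: hydrogen peroxide, OO
Why: Tamao–Fleming oxidation, in which fluoride cleaves the benzyl group from silicon and peroxide then inserts oxygen into the C3u–Si bond by a 1,2-shift with retention, so the hydroxyl stays cis to both aryl groups; the axial silyl group is gauche to the ring C2u–O1u bond, which disfavours Peterson-type ring opening.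

Step 11
Reactants: 18 all-cis chroman-3-ol
Product: 19 3u-O-benzyl ether of 18 (ring-D bromide, eight benzyl ethers)
Conditions: NaH, BnBr, Bu4NI (cat.), DMF, 0 °C to rt
Reagents that add atoms: benzyl bromide, BrCc1ccccc1
Why: Williamson etherification of the secondary alkoxide masks C3u–OH for the later dehydration step and is removed in the final hydrogenolysis.

Step 12
Reactants: 19 ring-D aryl bromide
Product: 21 ring-D methyl ketone (19 with Br replaced by acetyl on C4al), via aryl enol ether 20 (not isolated)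
Conditions: tributyl(1-ethoxyvinyl)stannane, Pd(P(t-Bu)3)2 (5 mol %), CsF, dioxane, 90 °C; then 1 M HCl, THF, rt
Reagents that add atoms: tributyl(1-ethoxyvinyl)stannane, CCCC[Sn](CCCC)(CCCC)C(=C)OCC; water, O
Why: Stille coupling with a bulky electron-rich phosphine and fluoride activation suits the hindered electron-rich aryl bromide, and dilute acid hydrolyses the enol ether to the acetyl group.

Step 13
Reactants: 21 ring-D methyl ketone
Product: 22 ortho-hydroxyacetophenone (21 with the benzyl ether on the C8al oxygen cleaved)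
Conditions: MgBr2·OEt2 (3 equiv), toluene–Et2O, rt to 50 °C; aq. HCl work-up
Reagents that add atoms: none
Why: Chelation-controlled debenzylation, in which only the ether oxygen ortho to the acetyl carbonyl can bind magnesium in a six-membered chelate, so the other nine ethers should remain.

Step 14
Reactants: 22 ortho-hydroxyacetophenone
Product: 23 methoxymethyl ether of 22
Conditions: MOMCl, i-Pr2NEt, Bu4NI (cat.), CH2Cl2, 0 °C to reflux
Reagents that add atoms: chloromethyl methyl ether, COCCl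
Why: Acetal protection of the phenol, so that the chalcone cannot cyclise and the epoxidation can be run in basic peroxide.

Step 15
Reactants: 23 MOM-protected acetophenone; 10 3,4-bis(benzyloxy)benzaldehyde
Product: 24 (E)-chalcone (ring D–CO–CH=CH–ring E)
Conditions: KOH, EtOH–THF, rt
Reagents that add atoms: none
Why: Claisen–Schmidt condensation (aldol addition and E1cB dehydration) gives the conjugated (E)-enone.

Step 16
Reactants: 24 (E)-chalcone
Product: 25 (αR,βS)-trans-epoxy ketone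
Conditions: poly-L-leucine, urea–H2O2, DBU, THF, rt
Reagents that add atoms: hydrogen peroxide (as urea adduct), OO
Why: Juliá–Colonna epoxidation, in which hydroperoxide adds to the enone bound at the helical peptide terminus and the L-polymer gives the (αR,βS)-epoxide under reagent control, far from the upper-unit stereocentres.

Step 17
Reactants: 25 (αR,βS)-epoxy ketone
Product: 27 (2R,3R)-trans-dihydroflavonol (ring F closed; C3l–OH; C4l ketone), via phenol epoxide 26 (not isolated)
Conditions: conc. HCl (cat.), MeOH–THF, 50 °C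
Reagents that add atoms: none
Why: Acid removes the acetal and the freed phenol opens the epoxide 6-endo at the benzylic carbon activated by the para-benzyloxy group; the Cα–O bond is untouched and becomes C3l, and C2l should settle trans to it either by invertive opening or, if the benzylic carbon ionises, by closure to the more stable diequatorial isomer.

Step 18
Reactants: 27 trans-dihydroflavonol
Product: 28 3l-O-benzyl ether of 27
Conditions: BnBr, Ag2O, 4 Å molecular sieves, CH2Cl2, rt, dark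
Reagents that add atoms: benzyl bromide, BrCc1ccccc1
Why: Silver oxide-mediated (Purdie-type) benzylation is non-basic, so the α-ketol should neither ring-open nor rearrange.

Step 19
Reactants: 28 3l-benzyloxyflavan-4l-one
Product: 29 3l-benzyloxyflavan-4l-ol (mainly the 3,4-trans epimer; both C4l epimers converge in step 20)
Conditions: NaBH4, MeOH–THF, 0 °C
Reagents that add atoms: none
Why: Borohydride reduction of the aryl ketone; the configuration of the new carbinol is of no consequence.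

Step 20
Reactants: 29 3l-benzyloxyflavan-4l-ol
Product: 30 (2R)-3l-benzyloxyflav-3-ene (enol ether C3l=C4l)
Conditions: Burgess reagent [methyl N-(triethylammoniumsulfonyl)carbamate], THF, 50 °C; chromatography on Et3N-treated silica
Reagents that add atoms: none
Why: Burgess dehydration of the electron-rich benzylic alcohol can remove only the C3l hydrogen, giving the aryl-conjugated enol ether; this erases C3l on purpose and keeps C2l.

Step 21
Reactants: 30 3l-benzyloxyflav-3-ene
Product: 32 deca-O-benzyl target (C3l–OBn cis to the C2l aryl; free C4l–OH trans to it), via alkylborane 31 (not isolated)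
Conditions: BH3·THF, THF, 0 °C to rt; then NaOH, H2O2, 0 °C
Reagents that add atoms: hydrogen peroxide, OO
Why: Hydroboration–oxidation of an enol ether puts boron on the carbon β to oxygen (C4l, also the less substituted alkene carbon) and hydrogen on C3l, both from the face opposite the C2l aryl, and oxidation with retention should give the 2,3-cis-3,4-trans arrangement.

Step 22
Reactants: 32 deca-O-benzyl target
Product: 33 target, (2R,3R,4R)-2-(3,4-dihydroxyphenyl)-4-[(2R,3R,4S)-2-(3,4-dihydroxyphenyl)-3,4,7,8-tetrahydroxychroman-6-yl]chroman-3,7,8-triol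
Conditions: H2 (1 atm), Pd(OH)2/C, THF–MeOH, rt, monitored and stopped at completion
Reagents that add atoms: none
Why: Catalytic hydrogenolysis cleaves the ten O-benzyl groups, while in neutral medium the benzylic C4l–OH and the two ring C2–O1 bonds react far more slowly and should persist.

**Compound list**

1 | pyrogallol (benzene-1,2,3-triol) | Oc1cccc(O)c1O | starting material
2 | 1,2,3-tris(benzyloxy)benzene | c1ccc(COc2cccc(OCc3ccccc3)c2OCc2ccccc2)cc1 | intermediate
3 | 1,2,3-tris(benzyloxy)-4,6-dibromobenzene | Brc1cc(Br)c(OCc2ccccc2)c(OCc2ccccc2)c1OCc1ccccc1 | intermediate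
4 | 2,3,4-trihydroxybenzaldehyde | O=Cc1ccc(O)c(O)c1O | starting material
5 | 2,3,4-tris(benzyloxy)benzaldehyde | O=Cc1ccc(OCc2ccccc2)c(OCc2ccccc2)c1OCc1ccccc1 | intermediate
6 | 3,4-bis(benzyloxy)-2-hydroxybenzaldehyde | O=Cc1ccc(OCc2ccccc2)c(OCc2ccccc2)c1O | intermediate
7 | [2,3,4-tris(benzyloxy)-5-bromophenyl]lithium | [Li]c1cc(Br)c(OCc2ccccc2)c(OCc2ccccc2)c1OCc1ccccc1 | intermediate (not isolated)
8 | sodium 2,3-bis(benzyloxy)-6-formylphenoxide | [Na+].[O-]c1c(C=O)ccc(OCc2ccccc2)c1OCc1ccccc1 | intermediate (not isolated)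
9 | racemic [3,4-bis(benzyloxy)-2-hydroxyphenyl][2,3,4-tris(benzyloxy)-5-bromophenyl]methanol | Oc1c(OCc2ccccc2)c(OCc2ccccc2)ccc1C(O)c1cc(Br)c(OCc2ccccc2)c(OCc2ccccc2)c1OCc1ccccc1 | intermediate
10 | 3,4-bis(benzyloxy)benzaldehyde | O=Cc1ccc(OCc2ccccc2)c(OCc2ccccc2)c1 | starting material
11 | 1,2-bis(benzyloxy)-4-(2,2-dibromovinyl)benzene | BrC(Br)=Cc1ccc(OCc2ccccc2)c(OCc2ccccc2)c1 | intermediate
12 | lithium [3,4-bis(benzyloxy)phenyl]acetylide | [Li]C#Cc1ccc(OCc2ccccc2)c(OCc2ccccc2)c1 | intermediate (not isolated)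
13 | benzyl{[3,4-bis(benzyloxy)phenyl]ethynyl}dimethylsilane | C[Si](C)(Cc1ccccc1)C#Cc1ccc(OCc2ccccc2)c(OCc2ccccc2)c1 | intermediate
14 | (Z)-benzyl{2-[3,4-bis(benzyloxy)phenyl]vinyl}dimethylsilane | C[Si](C)(Cc1ccccc1)/C=C\c1ccc(OCc2ccccc2)c(OCc2ccccc2)c1 | intermediate
15 | (E)-ortho-quinone methide, 2,3-bis(benzyloxy)-6-{[2,3,4-tris(benzyloxy)-5-bromophenyl]methylidene}cyclohexa-2,4-dien-1-one | O=C1C(OCc2ccccc2)=C(OCc2ccccc2)C=C/C1=C\c1cc(Br)c(OCc2ccccc2)c(OCc2ccccc2)c1OCc1ccccc1 | intermediate (not isolated)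
16 | all-cis (2R,3R,4S)-3-(benzyldimethylsilyl)-7,8-bis(benzyloxy)-2-[3,4-bis(benzyloxy)phenyl]-4-[2,3,4-tris(benzyloxy)-5-bromophenyl]chroman | O(Cc1ccccc1)c1ccc([C@H]2Oc3c(ccc(OCc4ccccc4)c3OCc3ccccc3)[C@@H](c3cc(Br)c(OCc4ccccc4)c(OCc4ccccc4)c3OCc3ccccc3)[C@H]2[Si](C)(C)Cc2ccccc2)cc1OCc1ccccc1 | intermediate
17 | C3u dimethylsilanol (16 with Si-benzyl replaced by Si–OH) | O(Cc1ccccc1)c1ccc([C@H]2Oc3c(ccc(OCc4ccccc4)c3OCc3ccccc3)[C@@H](c3cc(Br)c(OCc4ccccc4)c(OCc4ccccc4)c3OCc3ccccc3)[C@H]2[Si](C)(C)O)cc1OCc1ccccc1 | intermediate (not isolated)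
18 | all-cis (2R,3R,4S)-7,8-bis(benzyloxy)-2-[3,4-bis(benzyloxy)phenyl]-4-[2,3,4-tris(benzyloxy)-5-bromophenyl]chroman-3-ol | O(Cc1ccccc1)c1ccc([C@H]2Oc3c(ccc(OCc4ccccc4)c3OCc3ccccc3)[C@@H](c3cc(Br)c(OCc4ccccc4)c(OCc4ccccc4)c3OCc3ccccc3)[C@H]2O)cc1OCc1ccccc1 | intermediate
19 | 3u-O-benzyl ether of 18 | O(Cc1ccccc1)c1ccc([C@H]2Oc3c(ccc(OCc4ccccc4)c3OCc3ccccc3)[C@@H](c3cc(Br)c(OCc4ccccc4)c(OCc4ccccc4)c3OCc3ccccc3)[C@H]2OCc2ccccc2)cc1OCc1ccccc1 | intermediate
20 | ring-D 1-ethoxyvinyl arene (19 with Br replaced by C(OEt)=CH2) | O(Cc1ccccc1)c1ccc([C@H]2Oc3c(ccc(OCc4ccccc4)c3OCc3ccccc3)[C@@H](c3cc(C(=C)OCC)c(OCc4ccccc4)c(OCc4ccccc4)c3OCc3ccccc3)[C@H]2OCc2ccccc2)cc1OCc1ccccc1 | intermediate (not isolated)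
21 | ring-D methyl ketone (19 with Br replaced by acetyl) | O(Cc1ccccc1)c1ccc([C@H]2Oc3c(ccc(OCc4ccccc4)c3OCc3ccccc3)[C@@H](c3cc(C(C)=O)c(OCc4ccccc4)c(OCc4ccccc4)c3OCc3ccccc3)[C@H]2OCc2ccccc2)cc1OCc1ccccc1 | intermediate
22 | ortho-hydroxyacetophenone (21 with free OH ortho to acetyl) | O(Cc1ccccc1)c1ccc([C@H]2Oc3c(ccc(OCc4ccccc4)c3OCc3ccccc3)[C@@H](c3cc(C(C)=O)c(O)c(OCc4ccccc4)c3OCc3ccccc3)[C@H]2OCc2ccccc2)cc1OCc1ccccc1 | intermediate
23 | methoxymethyl ether of 22 | O(Cc1ccccc1)c1ccc([C@H]2Oc3c(ccc(OCc4ccccc4)c3OCc3ccccc3)[C@@H](c3cc(C(C)=O)c(OCOC)c(OCc4ccccc4)c3OCc3ccccc3)[C@H]2OCc2ccccc2)cc1OCc1ccccc1 | intermediate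
24 | (E)-chalcone from 23 and 10 | O(Cc1ccccc1)c1ccc([C@H]2Oc3c(ccc(OCc4ccccc4)c3OCc3ccccc3)[C@@H](c3cc(C(=O)/C=C/c4ccc(OCc5ccccc5)c(OCc5ccccc5)c4)c(OCOC)c(OCc4ccccc4)c3OCc3ccccc3)[C@H]2OCc2ccccc2)cc1OCc1ccccc1 | intermediate
25 | (αR,βS)-trans-epoxy ketone of 24 | O(Cc1ccccc1)c1ccc([C@H]2Oc3c(ccc(OCc4ccccc4)c3OCc3ccccc3)[C@@H](c3cc(C(=O)[C@@H]4O[C@H]4c4ccc(OCc5ccccc5)c(OCc5ccccc5)c4)c(OCOC)c(OCc4ccccc4)c3OCc3ccccc3)[C@H]2OCc2ccccc2)cc1OCc1ccccc1 | intermediate
26 | free-phenol epoxy ketone (25 without the methoxymethyl group) | O(Cc1ccccc1)c1ccc([C@H]2Oc3c(ccc(OCc4ccccc4)c3OCc3ccccc3)[C@@H](c3cc(C(=O)[C@@H]4O[C@H]4c4ccc(OCc5ccccc5)c(OCc5ccccc5)c4)c(O)c(OCc4ccccc4)c3OCc3ccccc3)[C@H]2OCc2ccccc2)cc1OCc1ccccc1 | intermediate (not isolated)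
27 | (2R,3R)-trans-dihydroflavonol lower unit on the 3u-O-benzyl upper unit | O(Cc1ccccc1)c1ccc([C@H]2Oc3c(ccc(OCc4ccccc4)c3OCc3ccccc3)[C@@H](c3cc4c(c(OCc5ccccc5)c3OCc3ccccc3)O[C@H](c3ccc(OCc5ccccc5)c(OCc5ccccc5)c3)[C@@H](O)C4=O)[C@H]2OCc2ccccc2)cc1OCc1ccccc1 | intermediate
28 | 3l-O-benzyl ether of 27 | O(Cc1ccccc1)c1ccc([C@H]2Oc3c(ccc(OCc4ccccc4)c3OCc3ccccc3)[C@@H](c3cc4c(c(OCc5ccccc5)c3OCc3ccccc3)O[C@H](c3ccc(OCc5ccccc5)c(OCc5ccccc5)c3)[C@@H](OCc3ccccc3)C4=O)[C@H]2OCc2ccccc2)cc1OCc1ccccc1 | intermediate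
29 | 3l-benzyloxyflavan-4l-ol, major 2,3-trans-3,4-trans epimer shown | O(Cc1ccccc1)c1ccc([C@H]2Oc3c(ccc(OCc4ccccc4)c3OCc3ccccc3)[C@@H](c3cc4c(c(OCc5ccccc5)c3OCc3ccccc3)O[C@H](c3ccc(OCc5ccccc5)c(OCc5ccccc5)c3)[C@@H](OCc3ccccc3)[C@@H]4O)[C@H]2OCc2ccccc2)cc1OCc1ccccc1 | intermediate
30 | (2R)-3l-benzyloxyflav-3-ene (C3l=C4l enol ether) | O(Cc1ccccc1)c1ccc([C@H]2Oc3c(ccc(OCc4ccccc4)c3OCc3ccccc3)[C@@H](c3cc4c(c(OCc5ccccc5)c3OCc3ccccc3)O[C@H](c3ccc(OCc5ccccc5)c(OCc5ccccc5)c3)C(OCc3ccccc3)=C4)[C@H]2OCc2ccccc2)cc1OCc1ccccc1 | intermediate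
31 | C4l alkylborane (BH2 on C4l trans to C3l–OBn, which is cis to the C2l aryl) | O(Cc1ccccc1)c1ccc([C@H]2Oc3c(ccc(OCc4ccccc4)c3OCc3ccccc3)[C@@H](c3cc4c(c(OCc5ccccc5)c3OCc3ccccc3)O[C@H](c3ccc(OCc5ccccc5)c(OCc5ccccc5)c3)[C@H](OCc3ccccc3)[C@H]4B)[C@H]2OCc2ccccc2)cc1OCc1ccccc1 | intermediate (not isolated)
32 | deca-O-benzyl target (all phenols, C3u–O and C3l–O benzylated; C4l–OH free) | O(Cc1ccccc1)c1ccc([C@H]2Oc3c(ccc(OCc4ccccc4)c3OCc3ccccc3)[C@@H](c3cc4c(c(OCc5ccccc5)c3OCc3ccccc3)O[C@H](c3ccc(OCc5ccccc5)c(OCc5ccccc5)c3)[C@H](OCc3ccccc3)[C@H]4O)[C@H]2OCc2ccccc2)cc1OCc1ccccc1 | intermediate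
33 | (2R,3R,4R)-2-(3,4-dihydroxyphenyl)-4-[(2R,3R,4S)-2-(3,4-dihydroxyphenyl)-3,4,7,8-tetrahydroxychroman-6-yl]chroman-3,7,8-triol | Oc1ccc([C@H]2Oc3c(ccc(O)c3O)[C@@H](c3cc4c(c(O)c3O)O[C@H](c3ccc(O)c(O)c3)[C@H](O)[C@H]4O)[C@H]2O)cc1O | target

**Step count and risk**

Total: 22 steps. Longest linear sequence: 17 steps (for example steps 1, 2, 5, 9 and then 10 to 22).

Steps most likely to fail:

1. Step 9 (proposed new method). The vinylsilane may be protodesilylated by the acid, the β-silyl cation may lose silicon before the oxygen closes, or the endo and facial selectivity may be poor. The fallback drops silicon and closes ring C by known reactions. Dibromoalkene 11 is treated with n-BuLi and then water to give 4-ethynyl-1,2-bis(benzyloxy)benzene F1. Benzhydrol 9 and F1 are joined in the acid-catalysed [4+2] addition of ortho-quinone methides to arylalkynes (FeCl3 cat., CH2Cl2) to give the racemic 2,4-diaryl-4H-chromene F2. Hydroboration–oxidation of this enol ether (BH3·THF; NaOH, H2O2) puts oxygen on C3u anti to the C4u aryl and gives the racemic 2,4-cis-2,3-trans-flavan-3-ol F3. Dess–Martin oxidation gives the flavan-3-one F4, and LiBH(s-Bu)3 at −78 °C delivers hydride from the face opposite the two cis aryl groups to give the racemic all-cis alcohol F5. F5 is resolved by preparative chromatography on a chiral stationary phase; the (2R) enantiomer is 18, and the route is rejoined at step 11.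

2. Step 21. Boron may add to C3l under the influence of the electron-rich ring D, or the β-benzyloxyborane may eliminate. The fallback sets out from dihydroflavonol 27 and replaces steps 18 to 21 by an epoxide route. Mesylation (MsCl, Et3N, CH2Cl2, 0 °C) gives the 3l-mesylate F6, and NaBH4 gives the 3,4-trans mesyloxy alcohol F7. K2CO3 in MeOH closes the C3l–C4l epoxide F8 by intramolecular displacement with inversion at C3l, so the epoxide oxygen is cis to the C2l aryl. Water (THF–H2O, buffered) opens it at the benzylic C4l anti to the C3l oxygen to give the 2,3-cis-3,4-trans diol F9. Hydrogenolysis of its nine benzyl ethers as in step 22 gives 33.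

3. Step 17. Methanol may capture the benzylic epoxide carbon, the electron-rich ring E may migrate, or configuration at C2l may be lost on ionisation. The fallback sets out from epoxide 25 and uses a two-stage thioether cyclisation. BnSH with SnCl4 (CH2Cl2, −20 °C) opens the epoxide at the benzylic carbon and removes the methoxymethyl group to give the α-hydroxy-β-benzylsulfanyl ketone F10. AgBF4 (CH2Cl2, 0 °C) then activates sulfur as a leaving group and the phenol closes ring F to give 27, where the route is rejoined at step 18.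

**Further compounds**

F1 | step 9 | 4-ethynyl-1,2-bis(benzyloxy)benzene | C#Cc1ccc(OCc2ccccc2)c(OCc2ccccc2)c1
F2 | step 9 | racemic 7,8-bis(benzyloxy)-2-[3,4-bis(benzyloxy)phenyl]-4-[2,3,4-tris(benzyloxy)-5-bromophenyl]-4H-chromene | O(Cc1ccccc1)c1ccc(C2=CC(c3cc(Br)c(OCc4ccccc4)c(OCc4ccccc4)c3OCc3ccccc3)c3ccc(OCc4ccccc4)c(OCc4ccccc4)c3O2)cc1OCc1ccccc1
F3 | step 9 | racemic 2,4-cis-2,3-trans chroman-3-ol (C3u epimer of 18; one enantiomer drawn) | O(Cc1ccccc1)c1ccc([C@H]2Oc3c(ccc(OCc4ccccc4)c3OCc3ccccc3)[C@@H](c3cc(Br)c(OCc4ccccc4)c(OCc4ccccc4)c3OCc3ccccc3)[C@@H]2O)cc1OCc1ccccc1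
F4 | step 9 | racemic 2,4-cis chroman-3-one (one enantiomer drawn) | O(Cc1ccccc1)c1ccc([C@H]2Oc3c(ccc(OCc4ccccc4)c3OCc3ccccc3)[C@@H](c3cc(Br)c(OCc4ccccc4)c(OCc4ccccc4)c3OCc3ccccc3)C2=O)cc1OCc1ccccc1
F5 | step 9 | racemic all-cis chroman-3-ol (18 and its mirror image; the mirror image is drawn) | O(Cc1ccccc1)c1ccc([C@@H]2Oc3c(ccc(OCc4ccccc4)c3OCc3ccccc3)[C@H](c3cc(Br)c(OCc4ccccc4)c(OCc4ccccc4)c3OCc3ccccc3)[C@@H]2O)cc1OCc1ccccc1
F6 | step 21 | 3l-O-methanesulfonate of 27 | O(Cc1ccccc1)c1ccc([C@H]2Oc3c(ccc(OCc4ccccc4)c3OCc3ccccc3)[C@@H](c3cc4c(c(OCc5ccccc5)c3OCc3ccccc3)O[C@H](c3ccc(OCc5ccccc5)c(OCc5ccccc5)c3)[C@@H](OS(C)(=O)=O)C4=O)[C@H]2OCc2ccccc2)cc1OCc1ccccc1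
F7 | step 21 | 2,3-trans-3,4-trans 3l-mesyloxyflavan-4l-ol | O(Cc1ccccc1)c1ccc([C@H]2Oc3c(ccc(OCc4ccccc4)c3OCc3ccccc3)[C@@H](c3cc4c(c(OCc5ccccc5)c3OCc3ccccc3)O[C@H](c3ccc(OCc5ccccc5)c(OCc5ccccc5)c3)[C@@H](OS(C)(=O)=O)[C@@H]4O)[C@H]2OCc2ccccc2)cc1OCc1ccccc1
F8 | step 21 | C3l–C4l epoxide cis to the C2l aryl | O(Cc1ccccc1)c1ccc([C@H]2Oc3c(ccc(OCc4ccccc4)c3OCc3ccccc3)[C@@H](c3cc4c(c(OCc5ccccc5)c3OCc3ccccc3)O[C@H](c3ccc(OCc5ccccc5)c(OCc5ccccc5)c3)[C@@H]5O[C@H]45)[C@H]2OCc2ccccc2)cc1OCc1ccccc1
F9 | step 21 | nona-O-benzyl target with free 2,3-cis-3,4-trans C3l,C4l diol | O(Cc1ccccc1)c1ccc([C@H]2Oc3c(ccc(OCc4ccccc4)c3OCc3ccccc3)[C@@H](c3cc4c(c(OCc5ccccc5)c3OCc3ccccc3)O[C@H](c3ccc(OCc5ccccc5)c(OCc5ccccc5)c3)[C@H](O)[C@H]4O)[C@H]2OCc2ccccc2)cc1OCc1ccccc1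
F10 | step 17 | α-hydroxy-β-benzylsulfanyl ketone with free ortho phenol (invertive opening product drawn; both β-epimers converge) | O(Cc1ccccc1)c1ccc([C@H]2Oc3c(ccc(OCc4ccccc4)c3OCc3ccccc3)[C@@H](c3cc(C(=O)[C@H](O)[C@H](SCc4ccccc4)c4ccc(OCc5ccccc5)c(OCc5ccccc5)c4)c(O)c(OCc4ccccc4)c3OCc3ccccc3)[C@H]2OCc2ccccc2)cc1OCc1ccccc1
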